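(The constants used here are invented; the result is computed.)

The reading at 5.0 min asks how much target is still there, and target can return to starting material, so I reckon with the fraction that stays and not with the fraction made.

    starting material + dissolved gas ⇌ target (K1 = 25 L mol⁻¹, k1 = 0.039 L mol⁻¹ s⁻¹)
    starting material → side product (k2 = 0.013 s⁻¹)
    starting material + protic impurity → quenched substrate (k3 = 0.011 L mol⁻¹ s⁻¹)
    gas phase ⇌ dissolved gas, rate k4*(csat - [dissolved gas]) (k4 = 0.21 s⁻¹, csat = 200 mM)

starting material 2.3 M; gas phase 200 mM (held); protic impurity 2.30 M; time 5.0 min

- at the start none of the gas is dissolved
- run time (flask): 5.0 min

- amount of target at 5.0 min, in percent of the starting material charged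
- the change that raises the amount of target at 5.0 min, in percent of the starting material charged most ("none" if none brings more than 2 percentage points) (grey / blue / none)
- amount of target at 5.0 min, in percent of the starting material charged, after blue

First I take the main step alone, with the dissolved gas at its saturation 200 mM, which makes the step pseudo-first-order in starting material at 0.00780 s⁻¹. At equilibrium the fraction of starting material left is

left = 16.7%

Adding the side product at 0.013 s⁻¹ cuts the target's share of what leaves the starting material to 37.5%. Adding the quench, at 0.0253 s⁻¹ with the impurity as charged, cuts it further:

share to target = 16.9%

The quench takes 54.9% of the starting material, and the two charges are equal, so I expect about 1.04 M of protic impurity late in the run. Target returns with the back constant 0.00156 s⁻¹, and at that impurity level 75.8% of what returns does not become target again. The product of the two is the leak, the first-order constant of final target loss, 0.00118 s⁻¹.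

fraction kept over the run = 70.1%

target = 11.9%

Doubling the saturation raises the share to 28.9%, a gain of 8.4 percentage points at the same fraction kept, so I choose grey. Blue shortens a transfer time of 4.76 s, which is shorter than the 21.7 s lifetime of the starting material, so I expect it to bring less than 2 points.

The forecast gives 11.4%, a little below my figure, with grey as best and 12.7% after blue. For the late fall of target it reckons that “net decay is about 0.0012 s⁻¹”.

The simulation gives 11.3%, with grey best at 8.4 points against 1.2 points for blue, which reaches 12.5%. Moving the charge of protic impurity to 1.17 M or 4.57 M shifts the amount of target by 5 points. For the neighbouring flask left until 12 min, the leak keeps 60.9% of the target present at 5.0 min, which predicts 6.88%, and that flask reads 6.90%.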